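The trimer is cut at its two C4→C8 bonds into three copies of one monomer, tetra-O-benzylepicatechin, and the monomer's pyran ring C is made by annulating an acyclic three-carbon chain onto ring A. The key step exploits that O1 and C4 sit on the neighbouring ring-A carbons C8a and C4a, with C4a flanked by the C5 oxygen. A 3,5-bis(benzyloxy)benzyne (C4a≡C8a) takes up a benzylic alkoxide at C8a, and the resulting C4a carbanion displaces a primary bromide, forming O1–C8a and C4–C4a in one operation. The precursor is a syn-configured bromo alcohol from an Evans glycolate aldol, which already carries C2 and C3. Both gallates are attached to monomers before the couplings.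

Key step: step 6

Remark on the chemistry: flavan numbering is used for every unit (O1, C2, C3, C4, C4a, C5 to C8, C8a; ring B primed). The unit with the free 3-OH is called upper, the unit with the C4 methylene lower. All three units are taken from the one synthetic monomer 18, and each gallate is introduced on a monomer with one molecule of acid 20. The facial sense of the aldol in step 3 is assumed to follow the usual chair model for the (S)-configured auxiliary.

Step 1
Reactants: 1 1,3,5-trifluorobenzene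
Product: 2 1,3-bis(benzyloxy)-5-fluorobenzene
Conditions: BnOH (2.2 equiv), NaH (2.3 equiv), NMP, 0 → 100 °C
Reagents that add atoms: benzyl alcohol, OCc1ccccc1
Why: Nucleophilic aromatic substitution (SNAr) should exchange two fluorides, each activated by the meta fluorines, and stop there because the dialkoxy ring is too electron-rich for a third exchange.

Step 2
Reactants: 3 (S)-4-benzyl-1,3-oxazolidin-2-one; 4 2-(allyloxy)acetic acid
Product: 6 (S)-3-[2-(allyloxy)acetyl]-4-benzyl-1,3-oxazolidin-2-one, via mixed pivalic anhydride 5 (not isolated)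
Conditions: PivCl, Et3N, THF, −20 °C; then 3, LiCl, rt
Reagents that add atoms: none
Why: N-acylation of the oxazolidinone through the mixed anhydride should occur at the unhindered glycolyl carbonyl and not at the pivaloyl carbonyl.

Step 3
Reactants: 6 (S)-3-[2-(allyloxy)acetyl]-4-benzyl-1,3-oxazolidin-2-one; 7 3,4-bis(benzyloxy)benzaldehyde
Product: 9 (S)-3-[(2S,3R)-2-(allyloxy)-3-[3,4-bis(benzyloxy)phenyl]-3-hydroxypropanoyl]-4-benzyl-1,3-oxazolidin-2-one, via Z boron enolate 8 (not isolated)
Conditions: Bu2BOTf, Et3N, CH2Cl2, −78 → 0 °C; 7, −78 → 0 °C; then pH 7 buffer, MeOH, H2O2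
Reagents that add atoms: none
Why: In this Evans syn aldol reaction the Z boron enolate should react through a Zimmerman–Traxler chair on the face away from the benzyl group of the auxiliary, setting the future flavan C3 (2S here) and C2 (3R here) in the syn relation that corresponds to the 2,3-cis ring.

Step 4
Reactants: 9 (S)-3-[(2S,3R)-2-(allyloxy)-3-[3,4-bis(benzyloxy)phenyl]-3-hydroxypropanoyl]-4-benzyl-1,3-oxazolidin-2-one
Product: 10 (1R,2R)-2-(allyloxy)-1-[3,4-bis(benzyloxy)phenyl]propane-1,3-diol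
Conditions: LiBH4, MeOH, THF, 0 °C
Reagents that add atoms: none
Why: Reductive cleavage of the imide by hydride attack at the exocyclic carbonyl should free the primary alcohol and the auxiliary without touching either stereocentre.

Step 5
Reactants: 10 (1R,2R)-2-(allyloxy)-1-[3,4-bis(benzyloxy)phenyl]propane-1,3-diol
Product: 11 (1R,2S)-2-(allyloxy)-1-[3,4-bis(benzyloxy)phenyl]-3-bromopropan-1-ol
Conditions: CBr4, PPh3, CH2Cl2, 0 °C
Reagents that add atoms: carbon tetrabromide, BrC(Br)(Br)Br
Why: In this Appel reaction the oxyphosphonium should form faster at the primary than at the hindered secondary benzylic hydroxyl and be displaced by bromide in an SN2 step.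

Step 6
Reactants: 2 1,3-bis(benzyloxy)-5-fluorobenzene; 11 (1R,2S)-2-(allyloxy)-1-[3,4-bis(benzyloxy)phenyl]-3-bromopropan-1-ol
Product: 16 3-O-allyl-5,7,3',4'-tetra-O-benzylepicatechin, via lithiated fluoroarene 12 (not isolated), via lithium alkoxide 13 (not isolated), via 3,5-bis(benzyloxy)benzyne 14 (not isolated), via aryllithium ether 15 (not isolated)
Conditions: 2, n-BuLi, THF, −78 °C; separately 11, n-BuLi, THF, −78 °C, then DMPU; lithiated 2 added slowly at −30 °C, then 0 °C
Reagents that add atoms: none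
Why: Proposed new method: n-BuLi lithiates 2 between fluorine and a benzyloxy group to give 12, which on warming loses LiF to aryne 14; alkoxide 13 adds to the aryne carbon that carried fluorine (future C8a), and the aryllithium 15 so formed at the neighbouring carbon (future C4a) displaces the primary bromide. The closest known reaction types are the aryne annulation in which a nucleophile adds and the aryl anion is caught by a tethered electrophile (xanthones from salicylates) and the Parham cyclialkylation of an ortho-lithiated aryl ether, known for flavans as a two-stage sequence after an SNAr etherification; their merger with an alkoxide bearing an alkyl bromide is the untested part. Ring C closes in the 6-exo-tet mode. No stereocentre is formed: C2 and C3 come from 11 and are retained because the carbinol C–O bond is not broken and C3 has no epimerisable hydrogen. Regioselectivity is needed in the addition to the aryne and is secured by the benzyloxy group (future C5–O) next to the carbon that becomes C4a, which stabilises the carbanion there, as in additions to 3-alkoxyarynes. Chemoselectivity is needed for the alkoxide over 12 as the aryne trap, to be secured by adding 12 slowly to the DMPU-activated alkoxide so that the aryne forms at low concentration in its presence, and the allyl ether at O3 cannot migrate, so the bromide cannot close to an epoxide.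

Step 7
Reactants: 16 3-O-allyl-5,7,3',4'-tetra-O-benzylepicatechin
Product: 18 5,7,3',4'-tetra-O-benzyl-(−)-epicatechin, via 1-propenyl ether 17 (not isolated)
Conditions: [Ir(cod)(PMePh2)2]PF6 (cat., H2-activated), THF, rt; then 1 M aq HCl, rt
Reagents that add atoms: none
Why: Allyl ether cleavage by iridium-hydride-catalysed isomerisation to the enol ether and mild acid hydrolysis should free the 3-OH while benzyl ethers and both stereocentres stay untouched.

Step 8
Reactants: 18 5,7,3',4'-tetra-O-benzyl-(−)-epicatechin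
Product: 19 4β-(2-ethoxyethoxy)-5,7,3',4'-tetra-O-benzylepicatechin
Conditions: DDQ, 2-ethoxyethanol, CH2Cl2, rt
Reagents that add atoms: 2-ethoxyethanol, CCOCCO
Why: Benzylic oxidation by DDQ (hydride abstraction at C4, assisted by the dioxygenated ring A) should give a cation that the alcohol traps on the face opposite the C2 aryl and C3 hydroxyl groups, setting C4 as the 4β (3,4-trans) ether.

Step 9
Reactants: 18 5,7,3',4'-tetra-O-benzyl-(−)-epicatechin; 20 3,4,5-tris(benzyloxy)benzoic acid
Product: 21 5,7,3',4'-tetra-O-benzylepicatechin 3-O-[3,4,5-tris(benzyloxy)benzoate]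
Conditions: DCC, DMAP, CH2Cl2, rt
Reagents that add atoms: none
Why: Steglich esterification should acylate the secondary C3 hydroxyl, the only free hydroxyl present, through the N-acylpyridinium ion without touching a stereocentre.

Step 10
Reactants: 19 4β-(2-ethoxyethoxy)-5,7,3',4'-tetra-O-benzylepicatechin; 20 3,4,5-tris(benzyloxy)benzoic acid
Product: 22 4β-(2-ethoxyethoxy)-5,7,3',4'-tetra-O-benzylepicatechin 3-O-[3,4,5-tris(benzyloxy)benzoate]
Conditions: DCC, DMAP, CH2Cl2, 0 °C → rt
Reagents that add atoms: none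
Why: Steglich esterification should acylate the C3 hydroxyl, the only free hydroxyl, while the acid-labile C4 ether survives the non-acidic carbodiimide conditions and no stereocentre is touched.

Step 11
Reactants: 22 4β-(2-ethoxyethoxy)-5,7,3',4'-tetra-O-benzylepicatechin 3-O-[3,4,5-tris(benzyloxy)benzoate]; 21 5,7,3',4'-tetra-O-benzylepicatechin 3-O-[3,4,5-tris(benzyloxy)benzoate]
Product: 23 octa-O-benzylprocyanidin B2 3,3''-bis[3,4,5-tris(benzyloxy)benzoate]
Conditions: Me3SiOTf (cat.), CH2Cl2, −78 → −20 °C, excess 21 (recovered)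
Reagents that add atoms: none
Why: In this Friedel–Crafts-type flavan condensation the Lewis acid ionises the C4 ether of 22 with anchimeric assistance by the 3-O-acyl carbonyl, which covers the α face, so C8 of 21, the most nucleophilic position of its ring A, should attack from the β face trans to the C3 oxygen and set the 4β→8 bond, while excess 21 suppresses self-condensation of 22.

Step 12
Reactants: 19 4β-(2-ethoxyethoxy)-5,7,3',4'-tetra-O-benzylepicatechin; 23 octa-O-benzylprocyanidin B2 3,3''-bis[3,4,5-tris(benzyloxy)benzoate]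
Product: 24 fully benzylated trimer (upper unit with free 3-OH, middle and lower units as tri-O-benzylgallates)
Conditions: Me3SiOTf (cat.), CH2Cl2, −78 → −40 °C, 19 added slowly
Reagents that add atoms: none
Why: The same Friedel–Crafts-type condensation should join the C4 cation from 19 to C8 of the 4-linked unit of 23 (the future middle unit), the only unsubstituted C8 and more reactive than the C6 positions, from the β face trans to the C3 hydroxyl, setting the second 4β→8 bond.

Step 13
Reactants: 24 fully benzylated trimer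
Product: 25 epicatechin-(4β→8)-epicatechin 3-O-gallate-(4β→8)-epicatechin 3-O-gallate (CNP0279403.1)
Conditions: H2 (1 atm), Pd(OH)2 on carbon, THF/MeOH/H2O, rt
Reagents that add atoms: none
Why: Hydrogenolysis of all eighteen benzyl ethers under neutral conditions should leave the two gallate esters and the acid-labile interflavan bonds intact.

Compound list
1 | 1,3,5-trifluorobenzene | Fc1cc(F)cc(F)c1 | starting material
2 | 1,3-bis(benzyloxy)-5-fluorobenzene | Fc1cc(OCc2ccccc2)cc(OCc2ccccc2)c1 | intermediate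
3 | (S)-4-benzyl-1,3-oxazolidin-2-one | O=C1N[C@@H](Cc2ccccc2)CO1 | starting material
4 | 2-(allyloxy)acetic acid | C=CCOCC(=O)O | starting material
5 | 2-(allyloxy)acetic pivalic anhydride | C=CCOCC(=O)OC(=O)C(C)(C)C | intermediate (not isolated)
6 | (S)-3-[2-(allyloxy)acetyl]-4-benzyl-1,3-oxazolidin-2-one | C=CCOCC(=O)N1C(=O)OC[C@@H]1Cc1ccccc1 | intermediate
7 | 3,4-bis(benzyloxy)benzaldehyde | O=Cc1ccc(OCc2ccccc2)c(OCc2ccccc2)c1 | starting material
8 | Z-configured dibutylboron enolate of 6 | CCCCB(CCCC)O/C(=C\OCC=C)N1C(=O)OC[C@@H]1Cc1ccccc1 | intermediate (not isolated)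
9 | (S)-3-[(2S,3R)-2-(allyloxy)-3-[3,4-bis(benzyloxy)phenyl]-3-hydroxypropanoyl]-4-benzyl-1,3-oxazolidin-2-one | C=CCO[C@H](C(=O)N1C(=O)OC[C@@H]1Cc1ccccc1)[C@H](O)c1ccc(OCc2ccccc2)c(OCc2ccccc2)c1 | intermediate
10 | (1R,2R)-2-(allyloxy)-1-[3,4-bis(benzyloxy)phenyl]propane-1,3-diol | C=CCO[C@H](CO)[C@H](O)c1ccc(OCc2ccccc2)c(OCc2ccccc2)c1 | intermediate
11 | (1R,2S)-2-(allyloxy)-1-[3,4-bis(benzyloxy)phenyl]-3-bromopropan-1-ol | C=CCO[C@H](CBr)[C@H](O)c1ccc(OCc2ccccc2)c(OCc2ccccc2)c1 | intermediate
12 | [2,4-bis(benzyloxy)-6-fluorophenyl]lithium | [Li]c1c(F)cc(OCc2ccccc2)cc1OCc1ccccc1 | intermediate (not isolated)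
13 | lithium alkoxide of 11 | C=CCO[C@H](CBr)[C@H](O[Li])c1ccc(OCc2ccccc2)c(OCc2ccccc2)c1 | intermediate (not isolated)
14 | 3,5-bis(benzyloxy)benzyne | C1#CC(OCc2ccccc2)=CC(OCc2ccccc2)=C1 | intermediate (not isolated)
15 | {2-[(1R,2S)-2-(allyloxy)-1-[3,4-bis(benzyloxy)phenyl]-3-bromopropoxy]-4,6-bis(benzyloxy)phenyl}lithium | C=CCO[C@H](CBr)[C@H](Oc1cc(OCc2ccccc2)cc(OCc2ccccc2)c1[Li])c1ccc(OCc2ccccc2)c(OCc2ccccc2)c1 | intermediate (not isolated)
16 | (2R,3R)-3-(allyloxy)-5,7-bis(benzyloxy)-2-[3,4-bis(benzyloxy)phenyl]chromane (3-O-allyl-5,7,3',4'-tetra-O-benzylepicatechin) | C=CCO[C@@H]1Cc2c(OCc3ccccc3)cc(OCc3ccccc3)cc2O[C@@H]1c1ccc(OCc2ccccc2)c(OCc2ccccc2)c1 | intermediate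
17 | 1-propenyl ether of 18 (3-O-(prop-1-enyl), E/Z mixture) | CC=CO[C@@H]1Cc2c(OCc3ccccc3)cc(OCc3ccccc3)cc2O[C@@H]1c1ccc(OCc2ccccc2)c(OCc2ccccc2)c1 | intermediate (not isolated)
18 | (2R,3R)-5,7-bis(benzyloxy)-2-[3,4-bis(benzyloxy)phenyl]chroman-3-ol (5,7,3',4'-tetra-O-benzyl-(−)-epicatechin) | O[C@@H]1Cc2c(OCc3ccccc3)cc(OCc3ccccc3)cc2O[C@@H]1c1ccc(OCc2ccccc2)c(OCc2ccccc2)c1 | intermediate
19 | (2R,3R,4S)-5,7-bis(benzyloxy)-2-[3,4-bis(benzyloxy)phenyl]-4-(2-ethoxyethoxy)chroman-3-ol (4β ether, 3,4-trans) | O[C@@H]1[C@@H](OCCOCC)c2c(OCc3ccccc3)cc(OCc3ccccc3)cc2O[C@@H]1c1ccc(OCc2ccccc2)c(OCc2ccccc2)c1 | intermediate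
20 | 3,4,5-tris(benzyloxy)benzoic acid | OC(=O)c1cc(OCc2ccccc2)c(OCc2ccccc2)c(OCc2ccccc2)c1 | starting material
21 | (2R,3R)-5,7-bis(benzyloxy)-2-[3,4-bis(benzyloxy)phenyl]chroman-3-yl 3,4,5-tris(benzyloxy)benzoate (5,7,3',4'-tetra-O-benzylepicatechin 3-O-tri-O-benzylgallate) | O=C(O[C@@H]1Cc2c(OCc3ccccc3)cc(OCc3ccccc3)cc2O[C@@H]1c1ccc(OCc2ccccc2)c(OCc2ccccc2)c1)c1cc(OCc2ccccc2)c(OCc2ccccc2)c(OCc2ccccc2)c1 | intermediate
22 | (2R,3R,4S)-5,7-bis(benzyloxy)-2-[3,4-bis(benzyloxy)phenyl]-4-(2-ethoxyethoxy)chroman-3-yl 3,4,5-tris(benzyloxy)benzoate (4β ether, 3,4-trans) | O=C(O[C@@H]1[C@@H](OCCOCC)c2c(OCc3ccccc3)cc(OCc3ccccc3)cc2O[C@@H]1c1ccc(OCc2ccccc2)c(OCc2ccccc2)c1)c1cc(OCc2ccccc2)c(OCc2ccccc2)c(OCc2ccccc2)c1 | intermediate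
23 | octa-O-benzylprocyanidin B2 3,3''-bis[3,4,5-tris(benzyloxy)benzoate] | O=C(O[C@@H]1[C@@H](c2c(OCc3ccccc3)cc(OCc3ccccc3)c3c2O[C@H](c2ccc(OCc4ccccc4)c(OCc4ccccc4)c2)[C@H](OC(=O)c2cc(OCc4ccccc4)c(OCc4ccccc4)c(OCc4ccccc4)c2)C3)c2c(OCc3ccccc3)cc(OCc3ccccc3)cc2O[C@@H]1c1ccc(OCc2ccccc2)c(OCc2ccccc2)c1)c1cc(OCc2ccccc2)c(OCc2ccccc2)c(OCc2ccccc2)c1 | intermediate
24 | 5,7,3',4'-tetra-O-benzylepicatechin-(4β→8)-[5,7,3',4'-tetra-O-benzylepicatechin 3-O-tri-O-benzylgallate]-(4β→8)-[5,7,3',4'-tetra-O-benzylepicatechin 3-O-tri-O-benzylgallate] | O=C(O[C@@H]1[C@@H](c2c(OCc3ccccc3)cc(OCc3ccccc3)c3c2O[C@H](c2ccc(OCc4ccccc4)c(OCc4ccccc4)c2)[C@H](OC(=O)c2cc(OCc4ccccc4)c(OCc4ccccc4)c(OCc4ccccc4)c2)C3)c2c(OCc3ccccc3)cc(OCc3ccccc3)c([C@H]3c4c(OCc5ccccc5)cc(OCc5ccccc5)cc4O[C@H](c4ccc(OCc5ccccc5)c(OCc5ccccc5)c4)[C@@H]3O)c2O[C@@H]1c1ccc(OCc2ccccc2)c(OCc2ccccc2)c1)c1cc(OCc2ccccc2)c(OCc2ccccc2)c(OCc2ccccc2)c1 | intermediate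
25 | epicatechin-(4β→8)-epicatechin 3-O-gallate-(4β→8)-epicatechin 3-O-gallate (upper 2R,3R,4R; middle 2R,3R,4S; lower 2R,3R) | O=C(O[C@@H]1[C@@H](c2c(O)cc(O)c3c2O[C@H](c2ccc(O)c(O)c2)[C@H](OC(=O)c2cc(O)c(O)c(O)c2)C3)c2c(O)cc(O)c([C@H]3c4c(O)cc(O)cc4O[C@H](c4ccc(O)c(O)c4)[C@@H]3O)c2O[C@@H]1c1ccc(O)c(O)c1)c1cc(O)c(O)c(O)c1 | target

Total step count: 13. Longest linear sequence: 11 steps (steps 2 to 8 and 10 to 13).

Steps most likely to fail

Step 6. The aryne may be intercepted by the ortho-lithiated fluoroarene faster than by the hindered lithium alkoxide, or the aryllithium may be protonated before ring closure, so that the two bonds do not form in one pass. The fallback makes them in two stages by known chemistry and sets out from 2 and 11. Ortho-lithiation of 2 (n-BuLi, THF, −78 °C) and quenching with methyl p-toluenesulfinate should give 1,5-bis(benzyloxy)-3-fluoro-2-(p-tolylsulfinyl)benzene F1 (racemic at sulfur). The sulfinyl group activates the fluoride for SNAr by the sodium alkoxide of 11 (NaH, THF/DMF, 0 °C), giving the sulfinyl aryl ether F2. PhLi (THF, −78 °C) then effects sulfoxide–lithium exchange to the same aryllithium 15, which cyclises onto the bromide. The fallback comes back to the route at 16.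

Step 12. The electrophile 19 may condense with itself through its own free C8, and the product may grow further, so that regiocontrol and chain length are lost against the hindered nucleophile 23. The fallback blocks that position and sets out from 18. Bromination with NBS (CH2Cl2, −78 °C) should give 8-bromo-5,7,3',4'-tetra-O-benzylepicatechin F3. DDQ and 2-ethoxyethanol then give its 4β-(2-ethoxyethoxy) ether F4, which can only act as the electrophile. Me3SiOTf-promoted condensation with 23 gives the 8-bromo analogue of the protected trimer F5. Hydrogenolysis (H2, Pd(OH)2 on carbon, Et3N, THF/MeOH/H2O) removes bromine together with the benzyl groups. The fallback comes back to the route at 25.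

Step 5. Under oxyphosphonium activation the electron-rich secondary benzylic alcohol may ionise or be substituted in competition with the primary site, which would cost site selectivity and the C1 configuration. The fallback separates activation from halide delivery and sets out from 10. Selective sulfonylation of the primary hydroxyl (TsCl, pyridine, 0 °C) should give (2R,3R)-2-(allyloxy)-3-[3,4-bis(benzyloxy)phenyl]-3-hydroxypropyl 4-methylbenzenesulfonate F6. Displacement with LiBr (acetone, 50 °C) under neutral conditions then gives the bromide. The fallback comes back to the route at 11.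

Further compounds
F1 | step 6 | 1,5-bis(benzyloxy)-3-fluoro-2-(p-tolylsulfinyl)benzene | Cc1ccc(cc1)S(=O)c1c(F)cc(OCc2ccccc2)cc1OCc1ccccc1
F2 | step 6 | 1-[(1R,2S)-2-(allyloxy)-1-[3,4-bis(benzyloxy)phenyl]-3-bromopropoxy]-3,5-bis(benzyloxy)-2-(p-tolylsulfinyl)benzene | C=CCO[C@H](CBr)[C@H](Oc1cc(OCc2ccccc2)cc(OCc2ccccc2)c1S(=O)c1ccc(C)cc1)c1ccc(OCc2ccccc2)c(OCc2ccccc2)c1
F3 | step 12 | (2R,3R)-8-bromo-5,7-bis(benzyloxy)-2-[3,4-bis(benzyloxy)phenyl]chroman-3-ol | O[C@@H]1Cc2c(OCc3ccccc3)cc(OCc3ccccc3)c(Br)c2O[C@@H]1c1ccc(OCc2ccccc2)c(OCc2ccccc2)c1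
F4 | step 12 | (2R,3R,4S)-8-bromo-5,7-bis(benzyloxy)-2-[3,4-bis(benzyloxy)phenyl]-4-(2-ethoxyethoxy)chroman-3-ol | O[C@@H]1[C@@H](OCCOCC)c2c(OCc3ccccc3)cc(OCc3ccccc3)c(Br)c2O[C@@H]1c1ccc(OCc2ccccc2)c(OCc2ccccc2)c1
F5 | step 12 | 8-bromo analogue of 24 (bromine at C8 of the upper unit) | O=C(O[C@@H]1[C@@H](c2c(OCc3ccccc3)cc(OCc3ccccc3)c3c2O[C@H](c2ccc(OCc4ccccc4)c(OCc4ccccc4)c2)[C@H](OC(=O)c2cc(OCc4ccccc4)c(OCc4ccccc4)c(OCc4ccccc4)c2)C3)c2c(OCc3ccccc3)cc(OCc3ccccc3)c([C@H]3c4c(OCc5ccccc5)cc(OCc5ccccc5)c(Br)c4O[C@H](c4ccc(OCc5ccccc5)c(OCc5ccccc5)c4)[C@@H]3O)c2O[C@@H]1c1ccc(OCc2ccccc2)c(OCc2ccccc2)c1)c1cc(OCc2ccccc2)c(OCc2ccccc2)c(OCc2ccccc2)c1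
F6 | step 5 | (2R,3R)-2-(allyloxy)-3-[3,4-bis(benzyloxy)phenyl]-3-hydroxypropyl 4-methylbenzenesulfonate | C=CCO[C@H](COS(=O)(=O)c1ccc(C)cc1)[C@H](O)c1ccc(OCc2ccccc2)c(OCc2ccccc2)c1
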